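**Plan**

- Numbering of the target: tetrahydrofuran O1, C2 (aryl), C3 (CH2OH), C4 (3,4-dimethoxybenzyl), C5. The retrosynthesis first cuts the benzylic O1–C2 bond, then in one three-component disconnection the C2–C3 bond (aldol) and the C4–CH2Ar bond (Michael).
- Enabling feature: the chain C5–C4–C3–CH2OH is oxygenated at both ends, with C4 β to the hydroxymethyl carbon. Folded into a temporary 5-alkoxyfuran-2(5H)-one ring (hydroxymethyl carbon as lactone C=O, C5 as acetal carbon), C4 becomes the Michael acceptor and C3 the enolate carbon. The benzylic CH2 is raised to the aldehyde level as a 1,3-dithiane so that it can act as the nucleophile.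
- Forward: dithiane anion, (5R)-menthyloxybutenolide and O-TIPS-vanillin are joined in one flask. Raney Ni then removes the dithiane and LiAlH4 opens the temporary lactone and releases menthol. The tetrahydrofuran ring is closed last by capture of the C2 benzylic cation by the C5 hydroxyl, and desilylation ends the route.
- Stereochemistry: C4 comes from the l-menthol-derived acetal centre (anti addition) and C3 from C4 (anti aldol). The trans lactone becomes the 3,4-cis tetrahydrofuran because the ring is re-closed through the other carbon on C3. C2 comes from C3 (2,3-trans closure; both carbinol epimers converge).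

Key step: step 3

Assumption: butenolide 5 is taken as a purchasable chiral building block. The carbinol carbon made in step 3 is expected as a mixture of epimers and is carried on as such, because that centre is re-set in step 6. "Menthyl" means (1R,2S,5R)-2-isopropyl-5-methylcyclohexyl throughout.

Step 1
Reactants: 1 vanillin (4-hydroxy-3-methoxybenzaldehyde)
Product: 2 3-methoxy-4-(triisopropylsilyloxy)benzaldehyde
Conditions: TIPSCl, imidazole, DMF, rt
Reagents that add atoms: triisopropylsilyl chloride, CC(C)[Si](Cl)(C(C)C)C(C)C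
Why: Imidazole-mediated silylation of a phenol; the bulky TIPS ether should mask the acidic phenol against n-BuLi, the lithium enolate and LiAlH4 and is stable to Raney Ni and mild acid.

Step 2
Reactants: 3 3,4-dimethoxybenzaldehyde (veratraldehyde)
Product: 4 2-(3,4-dimethoxyphenyl)-1,3-dithiane
Conditions: HS(CH2)3SH, BF3·OEt2 (cat.), CH2Cl2, 0 °C to rt
Reagents that add atoms: propane-1,3-dithiol, SCCCS
Why: Lewis-acid-catalysed dithioacetalisation turns the aldehyde carbon into an acyl-anion equivalent (Corey–Seebach umpolung), the later benzylic CH2 of the target.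

Step 3
Reactants: 4 2-(3,4-dimethoxyphenyl)-1,3-dithiane; 5 (5R)-5-[(1R,2S,5R)-menthyloxy]furan-2(5H)-one; 2 3-methoxy-4-(triisopropylsilyloxy)benzaldehyde
Product: 8 (3S,4R,5R)-3-{hydroxy[3-methoxy-4-(triisopropylsilyloxy)phenyl]methyl}-4-[2-(3,4-dimethoxyphenyl)-1,3-dithian-2-yl]-5-[(1R,2S,5R)-menthyloxy]dihydrofuran-2(3H)-one (both carbinol epimers), via 2-lithio-2-(3,4-dimethoxyphenyl)-1,3-dithiane 6 (not isolated), via lithium enolate of the Michael adduct 7 (not isolated)
Conditions: 4, n-BuLi, THF, −78 to −20 °C; then 5, −78 °C; then 2, −78 °C; AcOH quench at −78 °C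
Reagents that add atoms: none
Why: The sulfur-stabilised benzylic anion 6 adds 1,4 to C4 of butenolide 5, and the resulting lithium enolate 7 is trapped at C3 by aldehyde 2 in the same flask, so three components are joined and the C4–benzylic carbon bond and the C3–carbinol bond are formed in one operation. The closest known reaction type is the tandem Michael addition–aldol trapping of lithiated 2-aryl-1,3-dithianes on 5-alkoxyfuran-2(5H)-ones used for lignan lactones. No ring is closed in this step. The new centre at C4 is controlled by the C5 menthyloxy group on the flat five-membered ring (the nucleophile enters anti to it), the new centre at C3 is controlled by the bulky C4 dithianyl group (the aldehyde enters anti to it), and the carbinol centre is not controlled and need not be. The step needs 1,4- over 1,2-addition, which the delocalised aryl dithiane anion and the low temperature should secure, and it needs facial selectivity, which the acetal substituent next to the β-carbon should secure. Quenching cold with AcOH should prevent retro-aldol of the hindered aldolate.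

Step 4
Reactants: 8 tandem adduct (dithianyl hydroxy lactone)
Product: 9 (3S,4R,5R)-4-(3,4-dimethoxybenzyl)-3-{hydroxy[3-methoxy-4-(triisopropylsilyloxy)phenyl]methyl}-5-[(1R,2S,5R)-menthyloxy]dihydrofuran-2(3H)-one (both carbinol epimers)
Conditions: Raney Ni (W-2, deactivated in acetone), EtOH/THF, rt to 50 °C
Reagents that add atoms: none
Why: Raney Ni desulfurisation (Mozingo reduction) turns the dithioacetal into CH2; C–S cleavage should be much faster than hydrogenolysis of the benzylic C–OH, and the lactone acetal, silyl ether and both ring stereocentres are not touched.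

Step 5
Reactants: 9 benzyl hydroxy lactone
Product: 10 (2R,3R)-2-(3,4-dimethoxybenzyl)-3-{hydroxy[3-methoxy-4-(triisopropylsilyloxy)phenyl]methyl}butane-1,4-diol (both carbinol epimers)
Conditions: LiAlH4, THF, 0 °C to rt; then H2O, aq NaOH
Reagents that add atoms: none
Why: LiAlH4 reduces the lactone carbonyl to CH2OH and, after opening of the alkoxy lactone, the unmasked aldehyde at the former acetal carbon to the second CH2OH with release of menthol; hydride reduction should outrun epimerisation of the transient α-branched aldehyde, so both stereocentres are kept.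

Step 6
Reactants: 10 silyl-protected triol
Product: 12 {(2S,3R,4R)-4-(3,4-dimethoxybenzyl)-2-[3-methoxy-4-(triisopropylsilyloxy)phenyl]tetrahydrofuran-3-yl}methanol, via benzylic cation 11 (not isolated)
Conditions: camphorsulfonic acid (cat.), CH2Cl2, 0 °C
Reagents that add atoms: none
Why: SN1 cycloetherification: only the electron-rich para-silyloxy benzylic alcohol ionises, both carbinol epimers converge on the planar cation 11, and the primary hydroxyl on the benzyl-bearing carbon closes the ring 5-exo-trig (the other hydroxyl could only give an oxetane) with the aryl group trans to the C3 hydroxymethyl, which sets C2 as S under kinetic and thermodynamic preference.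

Step 7
Reactants: 12 silyl-protected tetrahydrofuran
Product: 13 4'-O-methyllariciresinol, [(2S,3R,4R)-4-(3,4-dimethoxybenzyl)-2-(4-hydroxy-3-methoxyphenyl)tetrahydrofuran-3-yl]methanol
Conditions: Bu4NF, AcOH, THF, 0 °C
Reagents that add atoms: none
Why: Fluoride-induced cleavage of the aryl silyl ether under buffered conditions frees the phenol without touching the acid-sensitive benzylic ether or any stereocentre.

**Compound list**

1 | vanillin | COc1cc(C=O)ccc1O | starting material
2 | 3-methoxy-4-(triisopropylsilyloxy)benzaldehyde | COc1cc(C=O)ccc1O[Si](C(C)C)(C(C)C)C(C)C | intermediate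
3 | 3,4-dimethoxybenzaldehyde | COc1ccc(C=O)cc1OC | starting material
4 | 2-(3,4-dimethoxyphenyl)-1,3-dithiane | COc1ccc(C2SCCCS2)cc1OC | intermediate
5 | (5R)-5-[(1R,2S,5R)-menthyloxy]furan-2(5H)-one | O=C1C=C[C@H](O[C@@H]2C[C@H](C)CC[C@H]2C(C)C)O1 | starting material
6 | 2-lithio-2-(3,4-dimethoxyphenyl)-1,3-dithiane | [Li]C1(c2ccc(OC)c(OC)c2)SCCCS1 | intermediate
7 | lithium enolate of (4R,5R)-4-[2-(3,4-dimethoxyphenyl)-1,3-dithian-2-yl]-5-[(1R,2S,5R)-menthyloxy]dihydrofuran-2(3H)-one | [Li]OC1=C[C@@H](C2(c3ccc(OC)c(OC)c3)SCCCS2)[C@H](O[C@@H]2C[C@H](C)CC[C@H]2C(C)C)O1 | intermediate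
8 | (3S,4R,5R)-3-{hydroxy[3-methoxy-4-(triisopropylsilyloxy)phenyl]methyl}-4-[2-(3,4-dimethoxyphenyl)-1,3-dithian-2-yl]-5-[(1R,2S,5R)-menthyloxy]dihydrofuran-2(3H)-one, carbinol epimers | O=C1[C@H](C(O)c2ccc(O[Si](C(C)C)(C(C)C)C(C)C)c(OC)c2)[C@@H](C2(c3ccc(OC)c(OC)c3)SCCCS2)[C@H](O[C@@H]2C[C@H](C)CC[C@H]2C(C)C)O1 | intermediate
9 | (3S,4R,5R)-4-(3,4-dimethoxybenzyl)-3-{hydroxy[3-methoxy-4-(triisopropylsilyloxy)phenyl]methyl}-5-[(1R,2S,5R)-menthyloxy]dihydrofuran-2(3H)-one, carbinol epimers | O=C1[C@H](C(O)c2ccc(O[Si](C(C)C)(C(C)C)C(C)C)c(OC)c2)[C@@H](Cc2ccc(OC)c(OC)c2)[C@H](O[C@@H]2C[C@H](C)CC[C@H]2C(C)C)O1 | intermediate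
10 | (2R,3R)-2-(3,4-dimethoxybenzyl)-3-{hydroxy[3-methoxy-4-(triisopropylsilyloxy)phenyl]methyl}butane-1,4-diol, carbinol epimers | COc1cc(C(O)[C@@H](CO)[C@H](CO)Cc2ccc(OC)c(OC)c2)ccc1O[Si](C(C)C)(C(C)C)C(C)C | intermediate
11 | benzylic cation formed from 10 by loss of water (para-silyloxy-stabilised) | COc1cc([CH+][C@@H](CO)[C@H](CO)Cc2ccc(OC)c(OC)c2)ccc1O[Si](C(C)C)(C(C)C)C(C)C | intermediate
12 | {(2S,3R,4R)-4-(3,4-dimethoxybenzyl)-2-[3-methoxy-4-(triisopropylsilyloxy)phenyl]tetrahydrofuran-3-yl}methanol | COc1cc([C@H]2OC[C@H](Cc3ccc(OC)c(OC)c3)[C@@H]2CO)ccc1O[Si](C(C)C)(C(C)C)C(C)C | intermediate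
13 | 4'-O-methyllariciresinol, [(2S,3R,4R)-4-(3,4-dimethoxybenzyl)-2-(4-hydroxy-3-methoxyphenyl)tetrahydrofuran-3-yl]methanol | COc1cc([C@H]2OC[C@H](Cc3ccc(OC)c(OC)c3)[C@@H]2CO)ccc1O | target

Total step count: 7. Longest linear sequence: 6 steps (step 2 or step 1, then steps 3 to 7).

**Steps most likely to fail**

Step 6. The ionised benzylic centre may be captured by carbon instead of oxygen: intramolecular Friedel–Crafts alkylation by the dimethoxyphenyl ring would give an aryltetralin irreversibly. The ring closure may also show poor 2,3-trans selectivity.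
The fallback sets out from 10 and changes the mechanism of ring closure from a cation to a neutral quinone methide. Desilylation of 10 with Bu4NF/AcOH in THF should give the free-phenol triol (2R,3R)-2-(3,4-dimethoxybenzyl)-3-[hydroxy(4-hydroxy-3-methoxyphenyl)methyl]butane-1,4-diol F1. With a trace of pyridinium p-toluenesulfonate in MeCN at rt, F1 should lose water to the para-quinone methide 4-[(2R,3R)-3-(3,4-dimethoxybenzyl)-4-hydroxy-2-(hydroxymethyl)butylidene]-2-methoxycyclohexa-2,5-dien-1-one F2. Reversible 1,6-addition of the primary hydroxyl to F2 (5-exo) should then give the 2,3-trans ether under thermodynamic control and under conditions too mild for Friedel–Crafts closure. This fallback comes back to the route at 13.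

Step 3. Addition may occur 1,2 at the lactone carbonyl, or the aldol trapping of the enolate flanked by the quaternary dithiane carbon may be slow or reversible, so that only the protonated Michael adduct is obtained.
The fallback sets out from 5 (with 4) and splits the one-flask event into separate operations. Addition of 6 to 5 and quenching with AcOH should give (4R,5R)-4-[2-(3,4-dimethoxyphenyl)-1,3-dithian-2-yl]-5-[(1R,2S,5R)-menthyloxy]dihydrofuran-2(3H)-one F3. Raney Ni desulfurisation should then give (4R,5R)-4-(3,4-dimethoxybenzyl)-5-[(1R,2S,5R)-menthyloxy]dihydrofuran-2(3H)-one F4. Deprotonation of F4 with LiN(iPr)2 in THF at −78 °C gives a far less hindered enolate, and a directed aldol with 2, anti to the C4 benzyl group, comes back to the route at 9.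

Step 4. On the nickel surface the electron-rich benzylic C–OH may be hydrogenolysed, residual alkali may cause retro-aldol or dehydration of the β-hydroxy lactone, or the hindered quaternary dithiane may be cleaved only slowly.
The fallback sets out from 8 and postpones the desulfurisation until no β-hydroxy carbonyl and no free benzylic alcohol remain. LiAlH4 reduction of 8 should give (2R,3R)-2-[2-(3,4-dimethoxyphenyl)-1,3-dithian-2-yl]-3-{hydroxy[3-methoxy-4-(triisopropylsilyloxy)phenyl]methyl}butane-1,4-diol F5. Closure with catalytic camphorsulfonic acid as in step 6 should give {(2S,3R,4R)-4-[2-(3,4-dimethoxyphenyl)-1,3-dithian-2-yl]-2-[3-methoxy-4-(triisopropylsilyloxy)phenyl]tetrahydrofuran-3-yl}methanol F6. Desulfurisation of F6 with nickel boride (NiCl2·6H2O, NaBH4, MeOH/THF, 0 °C) comes back to the route at 12.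

**Further compounds**

F1 | step 6 | (2R,3R)-2-(3,4-dimethoxybenzyl)-3-[hydroxy(4-hydroxy-3-methoxyphenyl)methyl]butane-1,4-diol, carbinol epimers | COc1cc(C(O)[C@@H](CO)[C@H](CO)Cc2ccc(OC)c(OC)c2)ccc1O
F2 | step 6 | 4-[(2R,3R)-3-(3,4-dimethoxybenzyl)-4-hydroxy-2-(hydroxymethyl)butylidene]-2-methoxycyclohexa-2,5-dien-1-one | COC1=CC(=C[C@@H](CO)[C@H](CO)Cc2ccc(OC)c(OC)c2)C=CC1=O
F3 | step 3 | (4R,5R)-4-[2-(3,4-dimethoxyphenyl)-1,3-dithian-2-yl]-5-[(1R,2S,5R)-menthyloxy]dihydrofuran-2(3H)-one | O=C1C[C@@H](C2(c3ccc(OC)c(OC)c3)SCCCS2)[C@H](O[C@@H]2C[C@H](C)CC[C@H]2C(C)C)O1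
F4 | step 3 | (4R,5R)-4-(3,4-dimethoxybenzyl)-5-[(1R,2S,5R)-menthyloxy]dihydrofuran-2(3H)-one | O=C1C[C@@H](Cc2ccc(OC)c(OC)c2)[C@H](O[C@@H]2C[C@H](C)CC[C@H]2C(C)C)O1
F5 | step 4 | (2R,3R)-2-[2-(3,4-dimethoxyphenyl)-1,3-dithian-2-yl]-3-{hydroxy[3-methoxy-4-(triisopropylsilyloxy)phenyl]methyl}butane-1,4-diol, carbinol epimers | COc1cc(C(O)[C@@H](CO)[C@H](CO)C2(c3ccc(OC)c(OC)c3)SCCCS2)ccc1O[Si](C(C)C)(C(C)C)C(C)C
F6 | step 4 | {(2S,3R,4R)-4-[2-(3,4-dimethoxyphenyl)-1,3-dithian-2-yl]-2-[3-methoxy-4-(triisopropylsilyloxy)phenyl]tetrahydrofuran-3-yl}methanol | COc1cc([C@H]2OC[C@H](C3(c4ccc(OC)c(OC)c4)SCCCS3)[C@@H]2CO)ccc1O[Si](C(C)C)(C(C)C)C(C)C
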